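## The problem

The target 29 is a biflavonoid. A (2S)-flavanone with a 5-methoxy and a 7-hydroxy group on ring A is joined through C3' of its ring B to C6'' of a 5'',7'',4'''-trihydroxyflavone. The bond C3'–C6'' lies between O4' on one side and O5'' and O7'' on the other. The flavone carbon is therefore doubly ortho-oxygenated, and a cross-coupling there would be slow and would compete with protodemetalation. The only stereocenter is C2, a benzylic ether carbon β to the C4 ketone. Base or hot acid opens ring C to the chalcone and recloses it without memory, and the para oxygen O4' eases this, so C2 must be set late by a catalyst and followed only by neutral operations. One of the six aromatic oxygens is a methyl ether peri to the C4 carbonyl, the ether that boron halides cleave first, so the five phenols need protecting groups that leave under neutral conditions. The flavone benzo ring is a phloroglucinol in which C6'' sits between two oxygens and para to the ring oxygen O1''. Closure of the pyranone onto a neighbouring oxygen would give the 8-aryl isomer, so the para oxygen must be distinguished from its two neighbours. The enabling feature is ring B, a 1,3,4-trisubstituted benzene with its carbon substituent at C1' para to O4' and the phloroglucinol ring at C3'. This is the pattern formed when an aryl ketene acetal adds across C6 and C3 of a 2-pyrone-5-carboxylate: the ester carbon becomes C2, the aryl-bearing carbon C3' and the acetal carbon C4'.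

## Retrosynthesis

**Protecting groups, 29 from 28.** No skeletal bond is cut first. The five phenols are carried as benzyl ethers in 28, so the last step is a neutral hydrogenolysis. Acetal groups would need acid after C2 is set, and extra methyl ethers could not be removed beside the O5 methyl ether.

**Ring C, 28 from 21 and 24.** The O1–C2 bond is cut (oxa-Michael addition), then the C2–C3 bond (Knoevenagel condensation), with a tert-butyl ester placed on C3 in alkylidene 25. The plain 2'-hydroxychalcone has no dependable enantioselective ring closure. The doubly activated alkylidene 25 binds a bifunctional thiourea, and the ester is lost afterwards. This separates the small ring A ketoester 24 from aldehyde 21, which holds the rest of the molecule. The forward reaction must give face selectivity at C2 and a decarboxylation that does not reopen the ring.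

**Oxidation level at C1', 21 from 18.** Aldehyde 21 is traced through alcohol 20 and acid 19 to methyl ester 18. An aldehyde could not pass through the enolate chemistry that builds the flavone, and a hydride reagent strong enough for an ester would attack the pyranone. The ester is therefore kept until the flavone is complete, and the acid is then reduced with borane.

**Flavone pyranone, 18 from 15 and 16.** The O1''–C2'' and C2''–C3'' bonds are cut, giving the ortho-hydroxyacetophenone 15 and the aroyl chloride 16 (Baker–Venkataraman logic through diketone 17). In 15 only the para oxygen is free and O5'' is benzylated, so only the 6-aryl flavone can form.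

**Acetyl group and oxygen pattern, 15 from 12.** The C4a''–C4'' bond is cut (Friedel–Crafts acetylation of 13 to 14, then deallylation). The phloroglucinol ring of 13 has two equivalent free positions, each beside the allyloxy group, so the acetyl group can only enter next to the para oxygen. Ether 13 comes from phenol 12 by benzylation of O4'. Allyl is chosen for the para oxygen because it survives the aqueous acid, strong base and heat used before the key step and leaves under neutral conditions.

**Ring B, 12 from 7 and 8.** The C2'–C3' and C4'–C5' bonds are cut, which opens ring B to methyl coumalate 8 and the bis(trimethylsilyl) ketene acetal 7. The neighbouring cut, the biaryl bond itself, would need a coupling at a carbon flanked by two benzyloxy groups. Here that bond is already present in the arylacetic acid. The forward reaction needs one regiochemistry, aryl meta and oxygen para to the ester.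

**Arylacetic acid, 7 from 1.** Ketene acetal 7 comes from acid 6 by double silylation. Acid 6 comes from aldehyde 3 by one-carbon homologation through enol ether 4 and aldehyde 5. Aldehyde 3 comes from 2,4,6-trihydroxybenzaldehyde 1 through the mono-allyl ether 2. The formyl group marks the carbon that becomes C6'', and its hydrogen bonds to the two flanking phenols leave the para phenol as the first to react.

**Ring A ketoester, 24 from 22.** Ketoester 24 comes from acetophenone 23 by tert-butoxycarbonylation of its enolate, and 23 from 22 by benzylation of the one phenol not hydrogen-bonded to the acetyl group.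

## Roads not taken

**Alternative 1:** Ring A is cut at C8–C8a and C4a–C5, leaving ring C as a chiral dihydropyranone. In the forward direction the 1,1-dimethoxy-3-silyloxybutadiene A3 would add to the brominated enone double bond of the (S)-5-bromo-2-aryl-2,3-dihydropyran-4-one A2. Loss of HBr, methanol and the silyl group would aromatise the new ring to A1, the target carrying four methoxymethyl ethers.
- Merits: C2 would be set before ring A exists, by an asymmetric hetero-Diels–Alder reaction of an aryl aldehyde, which does not rest on a reversible oxa-Michael equilibrium. The diene delivers O5 as methyl ether and O7 as free phenol, so ring A needs no protecting group.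
- Weak points: the double bond of A2 is a vinylogous ester, and a ketene acetal diene may stop at conjugate addition. Aromatisation releases HBr while C2 sits β to the carbonyl, and the final acid deprotection exposes the para-oxygenated benzylic C2 again.
- Comparison: this road only changes the flavanone end. A2 would come from the methoxymethyl analogue of 21, so the crowded C3'–C6'' bond still needs a coupling. At the flavanone end it is equal or slightly shorter and its C2-forming step is irreversible, which is better. The chosen plan sets against this a coupling-free biaryl, a key step with close precedent and a neutral last step.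

**Alternative 2:** The flavone benzo ring is cut at C6''–C7'' and C5''–C4a''. Heating the 3-alkoxycyclobutenone A5 with the aryl siloxyalkyne A6 would give phenol A4 by a Danheiser benzannulation (vinylketene formation, [2+2] addition, ring opening, 6π closure). A4 is a 2-arylphloroglucinol whose three oxygens carry hydrogen, triisopropylsilyl and 4-methoxybenzyl.
- Merits: like the chosen plan it builds a ring around the crowded bond. It is better in two respects. All three oxygens are differentiated in the ring-forming step, where the chosen plan relies on a selective mono-allylation in step 1. Ring B carries C1' as a dimethyl acetal, already at the aldehyde level, where the chosen plan spends steps 11 to 13 on the benzoate.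
- Weak points: A6 must be made from an ester by ynolate homologation and is sensitive, and A5 is also a prepared reagent. The free phenol of A4 needs another protection, and the acetal must survive removal of the 4-methoxybenzyl group and the acid closure of the flavone.
- Comparison: the chosen plan sets against the two advantages a commercial pyrone, an arylacetic acid from standard homologation, and one persistent protecting group.

**Alternative 3:** Ring A is attached last through O1–C8a and C4–C4a. Fluoride would release a 3-methoxy-5-(methoxymethoxy)benzyne from the ortho-silylaryl triflate A9. The carboxylate of cinnamic acid A8 adds to the aryne carbon remote from the methoxy group, and the aryl anion formed beside the methoxy group attacks the ester carbonyl. The product is the 2'-hydroxy-6'-methoxychalcone A7, and no ring is retained.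
- Merits: convergent, free of enolate chemistry, with the ring A regiochemistry set by the methoxy group. It is shorter at the ring A end than the chosen plan.
- Weak points: the aryl anion may be protonated before the acyl shift, giving the aryl cinnamate. A9 takes several steps. The product is a plain chalcone with no dependable enantioselective ring closure, which is why the chosen plan goes through alkylidene 25. The acetal groups need acid after C2 is set, and A8 still needs the biaryl from elsewhere.
- Comparison: the chosen plan gives up the shorter ring A end in exchange for control of C2 and a coupling-free biaryl.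

Key step: step 6

**Assumptions**

- The 3'–6'' biaryl axis has three ortho substituents and is taken to rotate freely at room temperature, so C2 is the only stereogenic element to control.
- The quinidine-derived member of the pseudoenantiomeric cinchona thiourea pair is taken to close ring C to the 2S configuration. If the sense is reversed on this substrate, the quinine-derived member replaces it with no other change.
- Compounds 1, 8, 16 and 22 are taken as purchased.

## Steps

Step 1
Reactants: 1 2,4,6-trihydroxybenzaldehyde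
Product: 2 4-(allyloxy)-2,6-dihydroxybenzaldehyde
Conditions: allyl bromide (1.0 equiv), KHCO3, DMF, 40 °C
Reagents that add atoms: allyl bromide, C=CCBr
Why: Williamson alkylation; the 4-hydroxyl is the only phenol not hydrogen-bonded to the formyl group and the most acidic, so one equivalent of electrophile with a bicarbonate base should alkylate it selectively.

Step 2
Reactants: 2 4-(allyloxy)-2,6-dihydroxybenzaldehyde
Product: 3 4-(allyloxy)-2,6-bis(benzyloxy)benzaldehyde
Conditions: BnBr (2.5 equiv), K2CO3, DMF, 70 °C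
Reagents that add atoms: benzyl bromide, BrCc1ccccc1
Why: Williamson benzylation of the two chelated phenols under forcing carbonate conditions; the allyl ether and the aldehyde are inert.

Step 3
Reactants: 3 4-(allyloxy)-2,6-bis(benzyloxy)benzaldehyde
Product: 4 5-(allyloxy)-1,3-bis(benzyloxy)-2-(2-methoxyvinyl)benzene (E/Z mixture)
Conditions: MeOCH2PPh3Cl, NaN(SiMe3)2, THF, 0 °C to rt
Reagents that add atoms: (methoxymethyl)triphenylphosphonium chloride, COC[P+](c1ccccc1)(c1ccccc1)c1ccccc1.[Cl-]
Why: Wittig methoxymethylenation; 2,6-dialkoxybenzaldehydes accept this small ylide, and both alkene isomers hydrolyse to the same aldehyde.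

Step 4
Reactants: 4 5-(allyloxy)-1,3-bis(benzyloxy)-2-(2-methoxyvinyl)benzene
Product: 6 2-[4-(allyloxy)-2,6-bis(benzyloxy)phenyl]acetic acid, via arylacetaldehyde 5 (not isolated)
Conditions: 2 M HCl, THF, rt; then NaClO2, NaH2PO4, 2-methyl-2-butene (excess), t-BuOH/H2O, 0 °C
Reagents that add atoms: water, O; sodium chlorite, [Na+].[O-]Cl=O
Why: Acid hydrolysis of the enol ether gives the sensitive arylacetaldehyde, which is oxidised at once by Pinnick oxidation; excess alkene scavenger keeps hypochlorite from the electron-rich ring and the allyl group.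

Step 5
Reactants: 6 2-[4-(allyloxy)-2,6-bis(benzyloxy)phenyl]acetic acid
Product: 7 {2-[4-(allyloxy)-2,6-bis(benzyloxy)phenyl]ethene-1,1-diyl}bis(oxy)bis(trimethylsilane), the bis(trimethylsilyl) ketene acetal of 6
Conditions: LiN(iPr)2 (2.2 equiv), THF, −78 °C; Me3SiCl (2.5 equiv), −78 °C to rt; filtered from LiCl in pentane under argon and used crude
Reagents that add atoms: chlorotrimethylsilane, C[Si](C)(C)Cl
Why: Double deprotonation of an arylacetic acid to its enediolate and O-silylation of both oxygens is the standard entry to bis(trimethylsilyl) ketene acetals; the ethers are inert to the amide base at low temperature.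

Step 6
Reactants: 7 bis(trimethylsilyl) ketene acetal of 2-[4-(allyloxy)-2,6-bis(benzyloxy)phenyl]acetic acid; 8 methyl coumalate
Product: 12 methyl 3-[4-(allyloxy)-2,6-bis(benzyloxy)phenyl]-4-hydroxybenzoate, via bridged lactone 9 (not isolated), via cyclohexadiene 10 (not isolated), via aryl silyl ether 11 (not isolated)
Conditions: toluene, 90 °C, sealed tube; then 1 M HCl, THF, rt
Reagents that add atoms: none
Why: This is an inverse-electron-demand Diels–Alder reaction of an electron-poor 2-pyrone with a ketene acetal followed by cycloreversion and elimination, the known route from methyl coumalate and ketene acetals or enol ethers to para-oxygenated benzoates. The pyrone reacts through its LUMO, which is largest at C6 (β to the ester, δ to the lactone carbonyl); the aryl-bearing carbon of 7, the nucleophilic end of the ketene acetal, bonds there and the acetal carbon bonds to C3, so ring B closes as a six-membered ring by [4+2] addition across C3 and C6 to give bridged lactone 9. Retro-[4+2] loss of CO2 from 9 gives cyclohexadiene 10, and 1,2-elimination of trimethylsilanol aromatises it to 11, whose silyl ether is cleaved in the acidic work-up. The selectivity needed is regiochemical (aryl meta and oxygen para to the ester) and follows from this polarity match whether the addition is concerted or passes through a zwitterion. The stereocenters of 9 and 10 are transient and none survives aromatisation. The allyl double bond is unactivated and should not compete as a dienophile at this temperature, and the aprotic non-polar medium protects the ketene acetal from protonation. The crowded C3'–C6'' bond is not formed here; it arrives with the arylacetic acid.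

Step 7
Reactants: 12 methyl 3-[4-(allyloxy)-2,6-bis(benzyloxy)phenyl]-4-hydroxybenzoate
Product: 13 methyl 3-[4-(allyloxy)-2,6-bis(benzyloxy)phenyl]-4-(benzyloxy)benzoate
Conditions: BnBr, K2CO3, DMF, 50 °C
Reagents that add atoms: benzyl bromide, BrCc1ccccc1
Why: Williamson benzylation of the acidic 4-hydroxybenzoate phenol; O4' now carries the persistent group while the para oxygen of the other ring keeps its distinct allyl group.

Step 8
Reactants: 13 methyl 3-[4-(allyloxy)-2,6-bis(benzyloxy)phenyl]-4-(benzyloxy)benzoate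
Product: 14 methyl 3-[3-acetyl-4-(allyloxy)-2,6-bis(benzyloxy)phenyl]-4-(benzyloxy)benzoate
Conditions: AcOH (2 equiv), (CF3CO)2O (3 equiv), CH2Cl2, 0 °C to rt
Reagents that add atoms: acetic acid, CC(=O)O
Why: Friedel–Crafts acylation by acetyl trifluoroacetate formed in situ; the only nucleophilic positions are the two equivalent CH positions of the trialkoxy ring, each ortho to the allyloxy group, so one acetyl group enters there and deactivates the ring. The benzoate ring is deactivated, and no strong Lewis acid is present to cleave benzyl ethers.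

Step 9
Reactants: 14 methyl 3-[3-acetyl-4-(allyloxy)-2,6-bis(benzyloxy)phenyl]-4-(benzyloxy)benzoate
Product: 15 methyl 3-[3-acetyl-2,6-bis(benzyloxy)-4-hydroxyphenyl]-4-(benzyloxy)benzoate
Conditions: Pd(PPh3)4 (5 mol%), morpholine, THF, rt
Reagents that add atoms: none
Why: Tsuji–Trost deallylation; zerovalent palladium ionises the aryl allyl ether, whose phenoxide is stabilised by the ortho acetyl group, and morpholine traps the allyl fragment. Benzyl ethers, ketone and ester are untouched.

Step 10
Reactants: 15 methyl 3-[3-acetyl-2,6-bis(benzyloxy)-4-hydroxyphenyl]-4-(benzyloxy)benzoate; 16 4-(benzyloxy)benzoyl chloride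
Product: 18 methyl 4-(benzyloxy)-3-{5,7-bis(benzyloxy)-2-[4-(benzyloxy)phenyl]-4-oxo-4H-chromen-6-yl}benzoate, via 1,3-diketone 17 (not isolated)
Conditions: LiN(SiMe3)2 (4 equiv), THF, −78 °C; 16, −78 °C to rt; aqueous HCl work-up; then AcOH, H2SO4 (cat.), 90 °C
Reagents that add atoms: none
Why: Direct form of the Baker–Venkataraman construction: the lithium phenoxide–enolate is aroylated on carbon to the 1,3-diketone, which cyclodehydrates in acid through its only free phenol. That phenol is the para oxygen and O5'' is benzylated, so the 6-aryl flavone is the only possible isomer; the non-enolisable benzoate is inert.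

Step 11
Reactants: 18 methyl 4-(benzyloxy)-3-{5,7-bis(benzyloxy)-2-[4-(benzyloxy)phenyl]-4-oxo-4H-chromen-6-yl}benzoate
Product: 19 4-(benzyloxy)-3-{5,7-bis(benzyloxy)-2-[4-(benzyloxy)phenyl]-4-oxo-4H-chromen-6-yl}benzoic acid
Conditions: LiOH·H2O, THF/MeOH/H2O, 45 °C; then 1 M HCl
Reagents that add atoms: lithium hydroxide, [Li+].[OH-]
Why: Ester saponification; any reversible opening of the pyranone by hydroxide is undone on acidification.

Step 12
Reactants: 19 4-(benzyloxy)-3-{5,7-bis(benzyloxy)-2-[4-(benzyloxy)phenyl]-4-oxo-4H-chromen-6-yl}benzoic acid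
Product: 20 5,7-bis(benzyloxy)-6-[2-(benzyloxy)-5-(hydroxymethyl)phenyl]-2-[4-(benzyloxy)phenyl]-4H-chromen-4-one
Conditions: BH3·SMe2 (3 equiv), THF, 0 °C to rt; MeOH quench
Reagents that add atoms: none
Why: Borane reduces carboxylic acids through acyloxyboranes much faster than it attacks the cross-conjugated pyranone carbonyl, which behaves as a vinylogous ester, or the electron-poor C2''–C3'' double bond.

Step 13
Reactants: 20 5,7-bis(benzyloxy)-6-[2-(benzyloxy)-5-(hydroxymethyl)phenyl]-2-[4-(benzyloxy)phenyl]-4H-chromen-4-one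
Product: 21 4-(benzyloxy)-3-{5,7-bis(benzyloxy)-2-[4-(benzyloxy)phenyl]-4-oxo-4H-chromen-6-yl}benzaldehyde
Conditions: activated MnO2 (excess), CH2Cl2, rt
Reagents that add atoms: none
Why: MnO2 oxidises benzylic alcohols to aldehydes without over-oxidation and leaves the flavone and benzyl ethers alone.

Step 14
Reactants: 22 1-(2,4-dihydroxy-6-methoxyphenyl)ethanone
Product: 23 1-[4-(benzyloxy)-2-hydroxy-6-methoxyphenyl]ethanone
Conditions: BnBr (1.05 equiv), K2CO3, acetone, reflux
Reagents that add atoms: benzyl bromide, BrCc1ccccc1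
Why: Williamson benzylation; the 2-hydroxyl is locked in a hydrogen bond to the acetyl group, so only the 4-hydroxyl reacts.

Step 15
Reactants: 23 1-[4-(benzyloxy)-2-hydroxy-6-methoxyphenyl]ethanone
Product: 24 tert-butyl 3-[4-(benzyloxy)-2-hydroxy-6-methoxyphenyl]-3-oxopropanoate
Conditions: LiN(SiMe3)2 (3.2 equiv), THF, −78 °C; Boc2O (1.1 equiv), −78 to −20 °C; aqueous NH4Cl
Reagents that add atoms: di-tert-butyl dicarbonate, CC(C)(C)OC(=O)OC(=O)OC(C)(C)C
Why: Claisen-type C-acylation of the lithium phenoxide–enolate with a dicarbonate, the third equivalent of base taking up the acidic product; low temperature and the bulky ester hold back closure to the 4-hydroxycoumarin.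

Step 16
Reactants: 21 4-(benzyloxy)-3-{5,7-bis(benzyloxy)-2-[4-(benzyloxy)phenyl]-4-oxo-4H-chromen-6-yl}benzaldehyde; 24 tert-butyl 3-[4-(benzyloxy)-2-hydroxy-6-methoxyphenyl]-3-oxopropanoate
Product: 25 tert-butyl 2-[4-(benzyloxy)-2-hydroxy-6-methoxybenzoyl]-3-(4-(benzyloxy)-3-{5,7-bis(benzyloxy)-2-[4-(benzyloxy)phenyl]-4-oxo-4H-chromen-6-yl}phenyl)acrylate (E/Z mixture)
Conditions: piperidine (0.2 equiv), AcOH (0.2 equiv), 4 Å MS, toluene, rt
Reagents that add atoms: none
Why: Knoevenagel condensation of a β-ketoester with an aryl aldehyde under amine/acid catalysis with removal of water; it is run at room temperature and stopped early to limit uncatalysed ring closure.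

Step 17
Reactants: 25 tert-butyl 2-[4-(benzyloxy)-2-hydroxy-6-methoxybenzoyl]-3-(4-(benzyloxy)-3-{5,7-bis(benzyloxy)-2-[4-(benzyloxy)phenyl]-4-oxo-4H-chromen-6-yl}phenyl)acrylate
Product: 28 (2S)-7-(benzyloxy)-2-(4-(benzyloxy)-3-{5,7-bis(benzyloxy)-2-[4-(benzyloxy)phenyl]-4-oxo-4H-chromen-6-yl}phenyl)-5-methoxychroman-4-one, via tert-butyl flavanone-3-carboxylate 26 (not isolated), via flavanone-3-carboxylic acid 27 (not isolated)
Conditions: quinidine-derived thiourea N-[3,5-bis(trifluoromethyl)phenyl]-N'-(9-deoxy-epi-quinidin-9-yl)thiourea (10 mol%), toluene, −25 °C; then TsOH·H2O (0.5 equiv), 80 °C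
Reagents that add atoms: none
Why: Catalytic asymmetric intramolecular oxa-Michael addition (6-endo-trig) to an alkylidene β-ketoester: the quinuclidine nitrogen deprotonates the phenol while the thiourea binds the ketoester, and the phenoxide adds to one face of the alkylidene to set C2 as S under catalyst control. Acid then cleaves the tert-butyl ester and the β-keto acid loses CO2, which removes the C3 stereocenter.

Step 18
Reactants: 28 (2S)-7-(benzyloxy)-2-(4-(benzyloxy)-3-{5,7-bis(benzyloxy)-2-[4-(benzyloxy)phenyl]-4-oxo-4H-chromen-6-yl}phenyl)-5-methoxychroman-4-one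
Product: 29 (2S)-7-hydroxy-2-{4-hydroxy-3-[5,7-dihydroxy-2-(4-hydroxyphenyl)-4-oxo-4H-chromen-6-yl]phenyl}-5-methoxychroman-4-one
Conditions: H2 (1 atm), 10% Pd/C, EtOAc/MeOH, rt
Reagents that add atoms: none
Why: Hydrogenolysis of the five benzyl ethers under neutral conditions should leave C2, the methyl ether, the flavone double bond and both carbonyl groups unchanged; the reaction is stopped once the benzyl ethers are consumed.

## Compound list

1 | 2,4,6-trihydroxybenzaldehyde | O=Cc1c(O)cc(O)cc1O | starting material
2 | 4-(allyloxy)-2,6-dihydroxybenzaldehyde | O=Cc1c(O)cc(OCC=C)cc1O | intermediate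
3 | 4-(allyloxy)-2,6-bis(benzyloxy)benzaldehyde | O=Cc1c(OCc2ccccc2)cc(OCC=C)cc1OCc1ccccc1 | intermediate
4 | 5-(allyloxy)-1,3-bis(benzyloxy)-2-(2-methoxyvinyl)benzene, E/Z mixture | COC=Cc1c(OCc2ccccc2)cc(OCC=C)cc1OCc1ccccc1 | intermediate
5 | 2-[4-(allyloxy)-2,6-bis(benzyloxy)phenyl]acetaldehyde | O=CCc1c(OCc2ccccc2)cc(OCC=C)cc1OCc1ccccc1 | intermediate
6 | 2-[4-(allyloxy)-2,6-bis(benzyloxy)phenyl]acetic acid | OC(=O)Cc1c(OCc2ccccc2)cc(OCC=C)cc1OCc1ccccc1 | intermediate
7 | bis(trimethylsilyl) ketene acetal of 6 | C=CCOc1cc(OCc2ccccc2)c(C=C(O[Si](C)(C)C)O[Si](C)(C)C)c(OCc2ccccc2)c1 | intermediate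
8 | methyl coumalate (methyl 2-oxo-2H-pyran-5-carboxylate) | COC(=O)C1=COC(=O)C=C1 | starting material
9 | methyl 7-[4-(allyloxy)-2,6-bis(benzyloxy)phenyl]-3-oxo-8,8-bis(trimethylsilyloxy)-2-oxabicyclo[2.2.2]oct-5-ene-6-carboxylate, racemic diastereomer mixture | COC(=O)C1=CC2C(=O)OC1C(c1c(OCc3ccccc3)cc(OCC=C)cc1OCc1ccccc1)C2(O[Si](C)(C)C)O[Si](C)(C)C | intermediate
10 | methyl 3-[4-(allyloxy)-2,6-bis(benzyloxy)phenyl]-4,4-bis(trimethylsilyloxy)cyclohexa-1,5-diene-1-carboxylate, racemic | COC(=O)C1=CC(c2c(OCc3ccccc3)cc(OCC=C)cc2OCc2ccccc2)C(O[Si](C)(C)C)(O[Si](C)(C)C)C=C1 | intermediate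
11 | methyl 3-[4-(allyloxy)-2,6-bis(benzyloxy)phenyl]-4-(trimethylsilyloxy)benzoate | COC(=O)c1ccc(O[Si](C)(C)C)c(-c2c(OCc3ccccc3)cc(OCC=C)cc2OCc2ccccc2)c1 | intermediate
12 | methyl 3-[4-(allyloxy)-2,6-bis(benzyloxy)phenyl]-4-hydroxybenzoate | COC(=O)c1ccc(O)c(-c2c(OCc3ccccc3)cc(OCC=C)cc2OCc2ccccc2)c1 | intermediate
13 | methyl 3-[4-(allyloxy)-2,6-bis(benzyloxy)phenyl]-4-(benzyloxy)benzoate | COC(=O)c1ccc(OCc2ccccc2)c(-c2c(OCc3ccccc3)cc(OCC=C)cc2OCc2ccccc2)c1 | intermediate
14 | methyl 3-[3-acetyl-4-(allyloxy)-2,6-bis(benzyloxy)phenyl]-4-(benzyloxy)benzoate | COC(=O)c1ccc(OCc2ccccc2)c(-c2c(OCc3ccccc3)cc(OCC=C)c(C(C)=O)c2OCc2ccccc2)c1 | intermediate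
15 | methyl 3-[3-acetyl-2,6-bis(benzyloxy)-4-hydroxyphenyl]-4-(benzyloxy)benzoate | COC(=O)c1ccc(OCc2ccccc2)c(-c2c(OCc3ccccc3)cc(O)c(C(C)=O)c2OCc2ccccc2)c1 | intermediate
16 | 4-(benzyloxy)benzoyl chloride | O=C(Cl)c1ccc(OCc2ccccc2)cc1 | starting material
17 | methyl 4-(benzyloxy)-3-{2,6-bis(benzyloxy)-3-[3-(4-(benzyloxy)phenyl)-3-oxopropanoyl]-4-hydroxyphenyl}benzoate | COC(=O)c1ccc(OCc2ccccc2)c(-c2c(OCc3ccccc3)cc(O)c(C(=O)CC(=O)c3ccc(OCc4ccccc4)cc3)c2OCc2ccccc2)c1 | intermediate
18 | methyl 4-(benzyloxy)-3-{5,7-bis(benzyloxy)-2-[4-(benzyloxy)phenyl]-4-oxo-4H-chromen-6-yl}benzoate | COC(=O)c1ccc(OCc2ccccc2)c(-c2c(OCc3ccccc3)cc3oc(-c4ccc(OCc5ccccc5)cc4)cc(=O)c3c2OCc2ccccc2)c1 | intermediate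
19 | 4-(benzyloxy)-3-{5,7-bis(benzyloxy)-2-[4-(benzyloxy)phenyl]-4-oxo-4H-chromen-6-yl}benzoic acid | OC(=O)c1ccc(OCc2ccccc2)c(-c2c(OCc3ccccc3)cc3oc(-c4ccc(OCc5ccccc5)cc4)cc(=O)c3c2OCc2ccccc2)c1 | intermediate
20 | 5,7-bis(benzyloxy)-6-[2-(benzyloxy)-5-(hydroxymethyl)phenyl]-2-[4-(benzyloxy)phenyl]-4H-chromen-4-one | OCc1ccc(OCc2ccccc2)c(-c2c(OCc3ccccc3)cc3oc(-c4ccc(OCc5ccccc5)cc4)cc(=O)c3c2OCc2ccccc2)c1 | intermediate
21 | 4-(benzyloxy)-3-{5,7-bis(benzyloxy)-2-[4-(benzyloxy)phenyl]-4-oxo-4H-chromen-6-yl}benzaldehyde | O=Cc1ccc(OCc2ccccc2)c(-c2c(OCc3ccccc3)cc3oc(-c4ccc(OCc5ccccc5)cc4)cc(=O)c3c2OCc2ccccc2)c1 | intermediate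
22 | 1-(2,4-dihydroxy-6-methoxyphenyl)ethanone | COc1cc(O)cc(O)c1C(C)=O | starting material
23 | 1-[4-(benzyloxy)-2-hydroxy-6-methoxyphenyl]ethanone | COc1cc(OCc2ccccc2)cc(O)c1C(C)=O | intermediate
24 | tert-butyl 3-[4-(benzyloxy)-2-hydroxy-6-methoxyphenyl]-3-oxopropanoate | COc1cc(OCc2ccccc2)cc(O)c1C(=O)CC(=O)OC(C)(C)C | intermediate
25 | tert-butyl 2-[4-(benzyloxy)-2-hydroxy-6-methoxybenzoyl]-3-(4-(benzyloxy)-3-{5,7-bis(benzyloxy)-2-[4-(benzyloxy)phenyl]-4-oxo-4H-chromen-6-yl}phenyl)acrylate, E/Z mixture | COc1cc(OCc2ccccc2)cc(O)c1C(=O)C(=Cc1ccc(OCc2ccccc2)c(-c2c(OCc3ccccc3)cc3oc(-c4ccc(OCc5ccccc5)cc4)cc(=O)c3c2OCc2ccccc2)c1)C(=O)OC(C)(C)C | intermediate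
26 | tert-butyl (2S)-7-(benzyloxy)-2-(4-(benzyloxy)-3-{5,7-bis(benzyloxy)-2-[4-(benzyloxy)phenyl]-4-oxo-4H-chromen-6-yl}phenyl)-5-methoxy-4-oxochromane-3-carboxylate, C3 epimers and enol | COc1cc(OCc2ccccc2)cc2c1C(=O)C(C(=O)OC(C)(C)C)[C@@H](c1ccc(OCc3ccccc3)c(-c3c(OCc4ccccc4)cc4oc(-c5ccc(OCc6ccccc6)cc5)cc(=O)c4c3OCc3ccccc3)c1)O2 | intermediate
27 | (2S)-7-(benzyloxy)-2-(4-(benzyloxy)-3-{5,7-bis(benzyloxy)-2-[4-(benzyloxy)phenyl]-4-oxo-4H-chromen-6-yl}phenyl)-5-methoxy-4-oxochromane-3-carboxylic acid, C3 epimers | COc1cc(OCc2ccccc2)cc2c1C(=O)C(C(=O)O)[C@@H](c1ccc(OCc3ccccc3)c(-c3c(OCc4ccccc4)cc4oc(-c5ccc(OCc6ccccc6)cc5)cc(=O)c4c3OCc3ccccc3)c1)O2 | intermediate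
28 | (2S)-7-(benzyloxy)-2-(4-(benzyloxy)-3-{5,7-bis(benzyloxy)-2-[4-(benzyloxy)phenyl]-4-oxo-4H-chromen-6-yl}phenyl)-5-methoxychroman-4-one | COc1cc(OCc2ccccc2)cc2c1C(=O)C[C@@H](c1ccc(OCc3ccccc3)c(-c3c(OCc4ccccc4)cc4oc(-c5ccc(OCc6ccccc6)cc5)cc(=O)c4c3OCc3ccccc3)c1)O2 | intermediate
29 | (2S)-7-hydroxy-2-{4-hydroxy-3-[5,7-dihydroxy-2-(4-hydroxyphenyl)-4-oxo-4H-chromen-6-yl]phenyl}-5-methoxychroman-4-one | COc1cc(O)cc2c1C(=O)C[C@@H](c1ccc(O)c(-c3c(O)cc4oc(-c5ccc(O)cc5)cc(=O)c4c3O)c1)O2 | target

## Step count and least certain steps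

Total: 18 steps. Longest linear sequence: 16 steps (steps 1 to 13, then 16 to 18). Steps 14 and 15 form the short ring A branch.

**Step 6 (key step).** The hindered aryl-bearing carbon may add to C6 of the pyrone without the second bond forming. The pyrone would then open to a glutaconate-type silyl ester (Mukaiyama–Michael addition and ring opening) instead of closing the bridged lactone. The ketene acetal may also be protonated by adventitious acid faster than it cycloadds.
Fallback: it sets out from aldehyde 3 and makes the biaryl bond by cross-coupling. Baeyer–Villiger oxidation of 3 with a peracid would give 4-(allyloxy)-2,6-bis(benzyloxy)phenyl formate F1, and methanolysis would give 4-(allyloxy)-2,6-bis(benzyloxy)phenol F2. Triflation would give 4-(allyloxy)-2,6-bis(benzyloxy)phenyl trifluoromethanesulfonate F3. Separately, purchased methyl 3-bromo-4-hydroxybenzoate would be benzylated to methyl 4-(benzyloxy)-3-bromobenzoate F4 and converted by Miyaura borylation (PdCl2(dppf), KOAc, bis(pinacolato)diboron) into methyl 4-(benzyloxy)-3-(4,4,5,5-tetramethyl-1,3,2-dioxaborolan-2-yl)benzoate F5. Suzuki–Miyaura coupling of F3 with F5 (Pd(OAc)2, a bulky biarylphosphine, K3PO4) would give 13, where the route resumes. The coupling is hindered, and the allyl ether is exposed to zerovalent palladium, which is why it is only the fallback.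

**Step 8.** Benzyl groups may be lost or may migrate in the acidic acylation medium, or trifluoroacetylation may compete with acetylation.
Fallback: it sets out from 13. Vilsmeier–Haack formylation, which is mild and fully compatible with aryl benzyl ethers, would give methyl 3-[4-(allyloxy)-2,6-bis(benzyloxy)-3-formylphenyl]-4-(benzyloxy)benzoate F6 at the same position. Addition of MeMgBr at −78 °C, where an aldehyde reacts far faster than a methyl benzoate, would give racemic methyl 3-[4-(allyloxy)-2,6-bis(benzyloxy)-3-(1-hydroxyethyl)phenyl]-4-(benzyloxy)benzoate F7. Dess–Martin oxidation would give 14.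

**Step 12.** Hydride may be delivered to the pyranone carbonyl or to the flavone double bond in competition with reduction of the acid.
Fallback: it sets out from acid 19 and uses no hydride reagent. Carbodiimide coupling with ethanethiol would give S-ethyl 4-(benzyloxy)-3-{5,7-bis(benzyloxy)-2-[4-(benzyloxy)phenyl]-4-oxo-4H-chromen-6-yl}benzothioate F8. Fukuyama reduction (Et3SiH, Pd/C, acetone) would give aldehyde 21 directly, bypassing 20.

**Step 15.** Acylation may occur at the phenoxide oxygen, followed by closure of the ketoester onto the phenol to a 4-hydroxycoumarin, or a bis-acylated product may form.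
Fallback: it sets out from 23. The phenol would be silylated to 1-[4-(benzyloxy)-2-(tert-butyldimethylsilyloxy)-6-methoxyphenyl]ethanone F9. The simple ketone enolate (LiN(iPr)2, then Boc2O) would be acylated to tert-butyl 3-[4-(benzyloxy)-2-(tert-butyldimethylsilyloxy)-6-methoxyphenyl]-3-oxopropanoate F10. Buffered fluoride would release 24.

**Step 17.** Uncatalysed ring closure during the condensation or before the catalyst acts would lower the enantiomeric purity. So would acid-promoted opening of ring C at 80 °C, which the para-benzyloxy group on ring B eases. The sense of induction on this substrate is also unproven.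
Fallback: it sets out from aldehyde 21 and ketone 23. Claisen–Schmidt condensation (KOH, EtOH/THF) would give (E)-1-[4-(benzyloxy)-2-hydroxy-6-methoxyphenyl]-3-(4-(benzyloxy)-3-{5,7-bis(benzyloxy)-2-[4-(benzyloxy)phenyl]-4-oxo-4H-chromen-6-yl}phenyl)prop-2-en-1-one F11. Ring closure with NaOAc in hot ethanol would give racemic 7-(benzyloxy)-2-(4-(benzyloxy)-3-{5,7-bis(benzyloxy)-2-[4-(benzyloxy)phenyl]-4-oxo-4H-chromen-6-yl}phenyl)-5-methoxychroman-4-one F12. Preparative chromatography on a polysaccharide chiral stationary phase would separate the 2S enantiomer, which is 28.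

## Further compounds

F1 | step 6 | 4-(allyloxy)-2,6-bis(benzyloxy)phenyl formate | O=COc1c(OCc2ccccc2)cc(OCC=C)cc1OCc1ccccc1
F2 | step 6 | 4-(allyloxy)-2,6-bis(benzyloxy)phenol | Oc1c(OCc2ccccc2)cc(OCC=C)cc1OCc1ccccc1
F3 | step 6 | 4-(allyloxy)-2,6-bis(benzyloxy)phenyl trifluoromethanesulfonate | O=S(=O)(Oc1c(OCc2ccccc2)cc(OCC=C)cc1OCc1ccccc1)C(F)(F)F
F4 | step 6 | methyl 4-(benzyloxy)-3-bromobenzoate | COC(=O)c1ccc(OCc2ccccc2)c(Br)c1
F5 | step 6 | methyl 4-(benzyloxy)-3-(4,4,5,5-tetramethyl-1,3,2-dioxaborolan-2-yl)benzoate | COC(=O)c1ccc(OCc2ccccc2)c(B2OC(C)(C)C(C)(C)O2)c1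
F6 | step 8 | methyl 3-[4-(allyloxy)-2,6-bis(benzyloxy)-3-formylphenyl]-4-(benzyloxy)benzoate | COC(=O)c1ccc(OCc2ccccc2)c(-c2c(OCc3ccccc3)cc(OCC=C)c(C=O)c2OCc2ccccc2)c1
F7 | step 8 | methyl 3-[4-(allyloxy)-2,6-bis(benzyloxy)-3-(1-hydroxyethyl)phenyl]-4-(benzyloxy)benzoate, racemic | COC(=O)c1ccc(OCc2ccccc2)c(-c2c(OCc3ccccc3)cc(OCC=C)c(C(C)O)c2OCc2ccccc2)c1
F8 | step 12 | S-ethyl 4-(benzyloxy)-3-{5,7-bis(benzyloxy)-2-[4-(benzyloxy)phenyl]-4-oxo-4H-chromen-6-yl}benzothioate | CCSC(=O)c1ccc(OCc2ccccc2)c(-c2c(OCc3ccccc3)cc3oc(-c4ccc(OCc5ccccc5)cc4)cc(=O)c3c2OCc2ccccc2)c1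
F9 | step 15 | 1-[4-(benzyloxy)-2-(tert-butyldimethylsilyloxy)-6-methoxyphenyl]ethanone | COc1cc(OCc2ccccc2)cc(O[Si](C)(C)C(C)(C)C)c1C(C)=O
F10 | step 15 | tert-butyl 3-[4-(benzyloxy)-2-(tert-butyldimethylsilyloxy)-6-methoxyphenyl]-3-oxopropanoate | COc1cc(OCc2ccccc2)cc(O[Si](C)(C)C(C)(C)C)c1C(=O)CC(=O)OC(C)(C)C
F11 | step 17 | (E)-1-[4-(benzyloxy)-2-hydroxy-6-methoxyphenyl]-3-(4-(benzyloxy)-3-{5,7-bis(benzyloxy)-2-[4-(benzyloxy)phenyl]-4-oxo-4H-chromen-6-yl}phenyl)prop-2-en-1-one | COc1cc(OCc2ccccc2)cc(O)c1C(=O)/C=C/c1ccc(OCc2ccccc2)c(-c2c(OCc3ccccc3)cc3oc(-c4ccc(OCc5ccccc5)cc4)cc(=O)c3c2OCc2ccccc2)c1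
F12 | step 17 | 7-(benzyloxy)-2-(4-(benzyloxy)-3-{5,7-bis(benzyloxy)-2-[4-(benzyloxy)phenyl]-4-oxo-4H-chromen-6-yl}phenyl)-5-methoxychroman-4-one, racemic | COc1cc(OCc2ccccc2)cc2c1C(=O)CC(c1ccc(OCc3ccccc3)c(-c3c(OCc4ccccc4)cc4oc(-c5ccc(OCc6ccccc6)cc5)cc(=O)c4c3OCc3ccccc3)c1)O2
A1 | alternative 1 | (2S)-7-hydroxy-5-methoxy-2-{4-(methoxymethoxy)-3-[5,7-bis(methoxymethoxy)-2-(4-(methoxymethoxy)phenyl)-4-oxo-4H-chromen-6-yl]phenyl}chroman-4-one | COc1cc(O)cc2c1C(=O)C[C@@H](c1ccc(OCOC)c(-c3c(OCOC)cc4oc(-c5ccc(OCOC)cc5)cc(=O)c4c3OCOC)c1)O2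
A2 | alternative 1 | (2S)-5-bromo-2-{4-(methoxymethoxy)-3-[5,7-bis(methoxymethoxy)-2-(4-(methoxymethoxy)phenyl)-4-oxo-4H-chromen-6-yl]phenyl}-2,3-dihydro-4H-pyran-4-one | O=C1C[C@@H](c2ccc(OCOC)c(-c3c(OCOC)cc4oc(-c5ccc(OCOC)cc5)cc(=O)c4c3OCOC)c2)OC=C1Br
A3 | alternative 1 | 1,1-dimethoxy-3-(trimethylsilyloxy)buta-1,3-diene | COC(OC)=CC(=C)O[Si](C)(C)C
A4 | alternative 2 | 2-[2-(benzyloxy)-5-(dimethoxymethyl)phenyl]-5-[(4-methoxybenzyl)oxy]-3-[(triisopropylsilyl)oxy]phenol | COc1ccc(COc2cc(O)c(-c3cc(C(OC)OC)ccc3OCc3ccccc3)c(O[Si](C(C)C)(C(C)C)C(C)C)c2)cc1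
A5 | alternative 2 | 3-[(4-methoxybenzyl)oxy]cyclobut-2-en-1-one | COc1ccc(COC2=CC(=O)C2)cc1
A6 | alternative 2 | ({[2-(benzyloxy)-5-(dimethoxymethyl)phenyl]ethynyl}oxy)triisopropylsilane | COC(OC)c1ccc(OCc2ccccc2)c(C#CO[Si](C(C)C)(C(C)C)C(C)C)c1
A7 | alternative 3 | (E)-1-[2-hydroxy-6-methoxy-4-(methoxymethoxy)phenyl]-3-{4-(methoxymethoxy)-3-[5,7-bis(methoxymethoxy)-2-(4-(methoxymethoxy)phenyl)-4-oxo-4H-chromen-6-yl]phenyl}prop-2-en-1-one | COc1cc(OCOC)cc(O)c1C(=O)/C=C/c1ccc(OCOC)c(-c3c(OCOC)cc4oc(-c5ccc(OCOC)cc5)cc(=O)c4c3OCOC)c1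
A8 | alternative 3 | (E)-3-{4-(methoxymethoxy)-3-[5,7-bis(methoxymethoxy)-2-(4-(methoxymethoxy)phenyl)-4-oxo-4H-chromen-6-yl]phenyl}acrylic acid | OC(=O)/C=C/c1ccc(OCOC)c(-c2c(OCOC)cc3oc(-c4ccc(OCOC)cc4)cc(=O)c3c2OCOC)c1
A9 | alternative 3 | 2-methoxy-4-(methoxymethoxy)-6-(trimethylsilyl)phenyl trifluoromethanesulfonate | COCOc1cc(OC)c(OS(=O)(=O)C(F)(F)F)c([Si](C)(C)C)c1
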